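## The problem

Guanipiperazine A (26) is a cis-2,5-disubstituted piperazine whose two benzylic arms are tied together by a diaryl ether. The arm on C2 ends in ring A, a phenol flanked by the ether oxygen and by C8 of a guanine; the arm on C5 ends in the para-phenylene ring B. The chain C2–CH2–ring A–O–ring B–CH2–C5, together with two ring atoms of the piperazine, forms a strained 14-membered cyclophane, and closing it is the central difficulty.

There are two stereocentres, C2 and C5, both S and cis. C5 maps onto an L-arylalanine and can be bought. Because the ansa chain cannot span a trans-2,5 arrangement, C5 and the bridge together dictate C2, so C2 may be created in the ring closure itself.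

The guanine is polar, poorly soluble and rich in N–H bonds, and belongs at the end. The catechol-type phenol is oxidation-prone, both secondary amines need masking, and any N-protected α-amino ester or aldehyde on the way can epimerise in base.

Two features of ring A invite an unconventional closure. Its benzylic CH2 is para to the phenolic OH, so this carbon can be unmasked as the exocyclic carbon of a para-quinone methide. The atom it must join, C2, lies between N1 and C3 and becomes a malonate-type carbanion once C3 is a lactam carbonyl and C2 carries an ester. Ring A also has only one open position ortho to the hydroxyl, so a late phenol-directed introduction of the guanine carbon is regiochemically unambiguous.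

## Retrosynthesis

**Guanine (26 ⇒ 25 ⇒ 21 + 22).** The two Boc groups of 25 are removed last. The imidazole ring is cut at C8–N7 and C8–N9, leading to salicylaldehyde 21 and commercial 2,5,6-triaminopyrimidin-4(3H)-one sulfate 22. The neighbouring cut, the C8–aryl bond, would need a protected 8-haloguanine and a metallated, hindered phenol. The chosen cut keeps the insoluble purine out of every earlier step. The forward reaction must be an oxidative condensation that spares a free phenol and two carbamates.

**Formyl group (21 ⇒ 20).** The aryl–CHO bond is cut to give bis-Boc cyclophane phenol 20. Phenoxide-directed formylation is ortho-specific, and 20 has one free ortho site and a blocked para site. Introducing the aldehyde earlier would expose it to borane and base.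

**Activating carbonyls (20 ⇒ 18 ⇒ 16).** The C3 methylene is traced back to the lactam carbonyl of 18, and the C2–H to the methyl ester of 16. These two carbonyls are the price of making C2 acidic. Both can be removed without touching C5, and the bridge forces the reprotonated C2 to be cis.

**Key cut (16 ⇒ 14 via 15).** The C2–CH2 bond to ring A is cut, giving 4-hydroxybenzyl sulfone 14, which ionises to para-quinone methide 15.
- The neighbouring cut at the diaryl ether oxygen is the classical closure. It needs a preformed cis-piperazine from two amino acids and a hot copper-mediated step on the strained ring.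
- The chosen cut needs one chiral building block instead of two, sets C2 through the bridge, and draws its driving force from re-aromatisation of ring A.
- Precursor 14 is a monocyclic piperazinone with a single stereocentre.
- The forward reaction must be an intramolecular 1,6-addition that outruns oligomerisation of a very reactive quinone methide.

**Arming and piperazinone (14 ⇒ 13 ⇒ 12 ⇒ 10).** The free phenol of 14 comes from benzyl ether 13, so the sulfone cannot ionise before it is wanted. The N1 carbamate of 13 comes from amine 12. The lactam bond N4–C3 of 12 is cut to the acyclic amino malonate 10. A substituent on the lactam nitrogen that would push the C5 arm axial was weighed. It was not adopted: it costs three steps, and the lactam N–H is far less acidic than C2–H.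

**Amine bond (10 ⇒ 8 + 9).** The N1–C6 bond is cut by reductive amination into α-amino aldehyde 8 and commercial dimethyl aminomalonate hydrochloride 9. Alkylating a tyrosine-derived 1,2-diamine with a bromomalonate would need three more steps. The forward step must not epimerise 8.

**Sulfone (8 ⇒ 7 ⇒ 4 ⇒ 3).** Aldehyde 8 comes from methyl ester 7. The C–S bond of 7 is cut to benzylic alcohol 4 and commercial sodium 4-toluenesulfinate 5, and 4 comes from aryl aldehyde 3. The ring A aldehyde must be consumed before the ester is reduced. The sulfone is inert to hydride, acid, amines and hydrogenolysis while the para oxygen is benzylated, so it is installed early.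

**Diaryl ether (3 ⇒ 1 + 2).** The C–O bond is cut so that ring B is the electrophile, commercial Boc-4-iodo-L-phenylalanine methyl ester 1, and ring A the nucleophile, commercial 4-(benzyloxy)-3-hydroxybenzaldehyde 2. The reverse polarity would pair a tyrosine phenol with an electron-rich, ortho-alkoxy aryl bromide. That coupling needs more forcing conditions and puts the α-centre at greater risk.

## Roads not taken

**Alternative 1:** The cut is the bond between the ring B ipso carbon and its benzylic CH2. The open precursor is dipeptide iodide A1, an N-phthaloyl arylalanyl-L-alanine 8-aminoquinoline amide carrying the 4-iodophenyl ether. With Pd(OAc)2 and AgOAc the quinoline amide directs palladation of the alanine methyl group, and the tethered aryl iodide couples to it to give cyclophane lactam A2.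
- Merits: both stereocentres are bought, and aminoquinoline-directed C–H arylation has been used to close peptide cyclophanes, so the ring closure belongs to a demonstrated reaction class. In that respect it is better founded than the chosen closure.
- Weak points: the alanine centre sits next to the palladacycle at about 110 °C and may epimerise. After closure the quinoline amide, notoriously hard to cleave, must be removed and the phthalimide opened. A diketopiperazine must then be closed inside the strained cyclophane, two lactams reduced, and a methyl ether cleaved with a strong Lewis acid.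
- Comparison: the chosen plan must set against this an unprecedented macrocyclisation and a stereocentre that is made instead of bought. In return it leaves one lactam instead of three amide-level carbonyls, a phenol that is already free, and a shorter route after ring closure.

**Alternative 2:** The cut is C8–N7 and C8–N9 of the purine. Macrocyclic salicylaldehyde A3 condenses with the 5- and 6-amino groups of 22, and the aminal is dehydrogenated to bis-Boc guanipiperazine A, A4.
- Merits: convergent, late, and tolerant. As a single transformation it is more reliable than step 9.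
- Weak point: it leaves the real problem, the cyclophane in A3, unsolved.
- Comparison: this road is absorbed into the chosen plan. A3 and A4 are the same structures as 21 and 25, and steps 12–13 are this disconnection. The chosen plan adds a way to reach A3.

**Alternative 3:** The cuts are N1–C2 and C2–C3. Azido aldehyde A5 closes by Staudinger–aza-Wittig reaction to the 14-membered cyclic imine A6. Cu(OTf)2 with 2,6-lutidine then converts the stannylmethyl carbamate into an α-amino radical that adds across the ring to the imine carbon, giving mono-Boc O-methyl piperazine A7.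
- Merits: the piperazine arrives at the correct oxidation level with its nitrogens differentiated. No decarboxylation or lactam reduction follows, which is a real saving over the chosen plan.
- Weak points: the imine comes from an enolisable arylacetaldehyde and can tautomerise into conjugation with ring A, hydrolyse or oligomerise. A strained macrocyclic aza-Wittig closure is itself untested. The method needs stoichiometric tin and copper, and the methyl ether again needs a harsh late demethylation.
- Comparison: the chosen plan spends two extra steps after ring closure. In return its closure is an irreversible C–C bond formation driven by aromatisation, from a bench-stable, tin-free precursor, and the phenol emerges free.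

Key step: step 9

Remark: compounds 12–15 are carried as mixtures of C2 epimers (C2 drawn without configuration), since this centre is planarised in step 9. Target 26 is drawn as the neutral free base. Piperazine atoms are numbered N1, C2 (ring A arm), C3, N4, C5 (ring B arm), C6 throughout; tosyl = 4-methylbenzenesulfonyl.

Step 1
Reactants: 1 Boc-4-iodo-L-phenylalanine methyl ester; 2 4-(benzyloxy)-3-hydroxybenzaldehyde
Product: 3 methyl (2S)-3-{4-[2-(benzyloxy)-5-formylphenoxy]phenyl}-2-(Boc-amino)propanoate
Conditions: CuI (10 mol %), N,N-dimethylglycine hydrochloride (30 mol %), Cs2CO3, 1,4-dioxane, 90 °C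
Reagents that add atoms: none
Why: Ligand-accelerated Ullmann diaryl ether synthesis; the unhindered para-alkyl aryl iodide and the guaiacol-type phenol are the pairing that couples at the lowest temperature, under carbonate/dioxane conditions in which an N-carbamoyl amino ester is expected to keep its configuration.

Step 2
Reactants: 3 diaryl ether aldehyde
Product: 4 methyl (2S)-3-{4-[2-(benzyloxy)-5-(hydroxymethyl)phenoxy]phenyl}-2-(Boc-amino)propanoate
Conditions: NaBH4, MeOH/THF, 0 °C
Reagents that add atoms: none
Why: Chemoselective borohydride reduction of the aryl aldehyde; methyl ester and carbamate are inert at 0 °C.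

Step 3
Reactants: 4 benzylic alcohol; 5 sodium 4-toluenesulfinate
Product: 7 methyl (2S)-3-{4-[2-(benzyloxy)-5-(tosylmethyl)phenoxy]phenyl}-2-(Boc-amino)propanoate, via benzylic bromide 6 (not isolated)
Conditions: CBr4, PPh3, CH2Cl2, 0 °C; solvent exchange; 5, DMF, rt
Reagents that add atoms: none
Why: Appel bromination of the electron-rich benzylic alcohol, then S-alkylation of the sulfinate by the soft benzylic bromide; the resulting sulfone cannot ionise while the para oxygen is benzylated.

Step 4
Reactants: 7 sulfone ester
Product: 8 tert-butyl N-[(2S)-1-{4-[2-(benzyloxy)-5-(tosylmethyl)phenoxy]phenyl}-3-oxopropan-2-yl]carbamate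
Conditions: i-Bu2AlH (2.2 equiv), CH2Cl2, −78 °C; MeOH, aq. potassium sodium tartrate (KNaC4H4O6)
Reagents that add atoms: none
Why: Partial reduction of an N-Boc α-amino methyl ester through the tetrahedral aluminate that is stable at −78 °C; sulfone and ethers are inert, and the aldehyde is used crude at once to limit α-epimerisation.

Step 5
Reactants: 8 amino aldehyde; 9 dimethyl aminomalonate hydrochloride
Product: 10 dimethyl 2-{[(2S)-2-(Boc-amino)-3-{4-[2-(benzyloxy)-5-(tosylmethyl)phenoxy]phenyl}propyl]amino}malonate
Conditions: Et3N (1 equiv), NaBH(OAc)3, 4 Å MS, ClCH2CH2Cl, 0 °C to rt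
Reagents that add atoms: none
Why: Reductive amination with triacetoxyborohydride, which reduces the iminium ion faster than it can tautomerise to the enamine, so the α-centre should survive; both imine tautomers of the aminomalonate give the same amine.

Step 6
Reactants: 10 Boc-amino malonate
Product: 12 methyl (2RS,5S)-5-{4-[2-(benzyloxy)-5-(tosylmethyl)phenoxy]benzyl}-3-oxopiperazine-2-carboxylate, via diamine bis(trifluoroacetate) 11 (not isolated)
Conditions: CF3CO2H, CH2Cl2, 0 °C to rt; concentrate; Et3N, MeOH, 50 °C
Reagents that add atoms: none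
Why: Acidolysis of the carbamate, then 6-exo-trig aminolysis of one of the two equivalent malonate esters by the freed primary amine closes the lactam N4–C3; the aryl benzyl ether and the sulfone tolerate brief trifluoroacetic acid, and C5 is no longer α to a carbonyl from here on.

Step 7
Reactants: 12 piperazinone amine
Product: 13 1-tert-butyl 2-methyl (2RS,5S)-5-{4-[2-(benzyloxy)-5-(tosylmethyl)phenoxy]benzyl}-3-oxopiperazine-1,2-dicarboxylate
Conditions: Boc2O, i-Pr2NEt, THF, 45 °C
Reagents that add atoms: di-tert-butyl dicarbonate, CC(C)(C)OC(=O)OC(=O)OC(C)(C)C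
Why: Carbamoylation of the ring amine N1; without DMAP the lactam N–H is not acylated, and the carbamate later prevents N-attack on the quinone methide and helps acidify C2–H.

Step 8
Reactants: 13 benzyl ether
Product: 14 1-tert-butyl 2-methyl (2RS,5S)-5-{4-[2-hydroxy-5-(tosylmethyl)phenoxy]benzyl}-3-oxopiperazine-1,2-dicarboxylate
Conditions: H2 (1 atm), 10% Pd/C, EtOAc/THF, rt
Reagents that add atoms: none
Why: Hydrogenolysis of the aryl benzyl ether under neutral conditions; benzylic sulfone, diaryl ether, carbamate and esters are inert, and the 4-hydroxybenzyl sulfone is stable until base is added.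

Step 9
Reactants: 14 4-hydroxybenzyl sulfone
Product: 16 macrocyclic (2S,5S)-piperazinone ester with free ring A phenol, via quinone methide 15 (not isolated)
Conditions: Cs2CO3 (3 equiv), 4 Å MS, MeCN (1 mM, slow addition of 14), 40 °C; aq. NH4Cl
Reagents that add atoms: none
Why: Proposed new method: Cs2CO3 forms the phenoxide and the C2 cesium enolate of 14; the phenoxide expels 4-toluenesulfinate in a vinylogous E1cB (1,6-) elimination to give para-quinone methide 15, and the soft enolate carbon adds to its exocyclic methylene, with the regained aromaticity of ring A paying for the strain of the cyclophane. The closest known reaction type is the intermolecular base-mediated 1,6-addition of malonate-type carbon acids to para-quinone methides released in situ from 4-hydroxybenzyl sulfones; using it to close a macrocycle is new. The 14-membered ring closes in a 14-endo-trig mode, because both carbons of the exocyclic C=C end up inside the new ring, which is no constraint at this ring size. The new quaternary centre C2 is controlled by C5: the enolate is planar, so both C2 epimers of 14 converge, and the tether from C5 through ring B and the ether oxygen can deliver the methylene only to the face cis to the C5 arm, giving (2S,5S). The step needs intramolecular C-alkylation to beat oligomerisation, O-alkylation and capture by water; slow addition at high dilution keeps 15 scarce, re-addition of sulfinate and O-adducts are reversible whereas the C–C adduct is not, and molecular sieves exclude water. The carbamate on N1 and the un-ionised lactam N–H leave carbon as the only competent internal nucleophile.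

Step 10
Reactants: 16 macrocyclic piperazinone ester
Product: 18 macrocyclic (2S,5S)-1-Boc-3-oxopiperazine phenol, via carboxylic acid 17 (not isolated)
Conditions: LiOH, THF/MeOH/H2O, 40 °C; 1 M HCl to pH 3, 0 °C; 1,4-dioxane, 90 °C
Reagents that add atoms: none
Why: Saponification of the malonate-type methyl ester and thermal decarboxylation of the α-amino malonamic acid through its cyclic transition state; the lactam enol can only be protonated to the cis isomer because the bridge cannot span a trans-2,5 arrangement, so C2 stays S.

Step 11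
Reactants: 18 macrocyclic lactam
Product: 20 N1,N4-bis-Boc macrocyclic (2S,5S)-piperazine phenol, via mono-Boc piperazine 19 (not isolated)
Conditions: BH3·THF, THF, 65 °C; MeOH, 65 °C; then Boc2O, Et3N, CH2Cl2, rt
Reagents that add atoms: di-tert-butyl dicarbonate, CC(C)(C)OC(=O)OC(=O)OC(C)(C)C
Why: Electrophilic borane reduces the secondary lactam to the amine and spares the carbamate, methanolysis breaks the amine–borane, and the crude secondary amine is carbamoylated; the non-basic conditions leave C2 untouched.

Step 12
Reactants: 20 bis-Boc phenol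
Product: 21 bis-Boc macrocyclic salicylaldehyde (formyl group ortho to the ring A hydroxyl)
Conditions: MgCl2, Et3N, (CH2O)n, MeCN, 80 °C
Reagents that add atoms: paraformaldehyde, C=O
Why: Casnati–Skattebøl ortho-formylation: the magnesium phenoxide delivers formaldehyde to the ortho carbon and a second formaldehyde oxidises the benzylic alkoxide; the only free ortho site is used, and the para site is blocked.

Step 13
Reactants: 21 salicylaldehyde; 22 2,5,6-triaminopyrimidin-4(3H)-one sulfate
Product: 25 N1,N4-bis-Boc guanipiperazine A, via Schiff base 23 (not isolated), via dihydropurine 24 (not isolated)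
Conditions: NaOAc, DMSO/H2O, 60 °C; then FeCl3·6H2O (10 mol %), air, 80 °C
Reagents that add atoms: none
Why: Traube-type oxidative purine annulation: the 5-amino group, the only amine-like nitrogen of 22, forms the imine, the 6-amino group closes the aminal, and iron-catalysed aerobic dehydrogenation aromatises the imidazole ring; the buffered medium spares both carbamates.

Step 14
Reactants: 25 bis-Boc guanipiperazine A
Product: 26 guanipiperazine A
Conditions: CF3CO2H, CH2Cl2, rt; then aq. NH3 to pH 8
Reagents that add atoms: none
Why: Acidolysis of both carbamates; guanine, diaryl ether and phenol are stable to trifluoroacetic acid, and neither stereocentre is α to a carbonyl.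

## Compound list

1 | Boc-4-iodo-L-phenylalanine methyl ester | CC(C)(C)OC(=O)N[C@@H](Cc1ccc(I)cc1)C(=O)OC | starting material
2 | 4-(benzyloxy)-3-hydroxybenzaldehyde | O=Cc1ccc(OCc2ccccc2)c(O)c1 | starting material
3 | methyl (2S)-3-{4-[2-(benzyloxy)-5-formylphenoxy]phenyl}-2-(Boc-amino)propanoate | CC(C)(C)OC(=O)N[C@@H](Cc1ccc(Oc2cc(C=O)ccc2OCc2ccccc2)cc1)C(=O)OC | intermediate
4 | methyl (2S)-3-{4-[2-(benzyloxy)-5-(hydroxymethyl)phenoxy]phenyl}-2-(Boc-amino)propanoate | CC(C)(C)OC(=O)N[C@@H](Cc1ccc(Oc2cc(CO)ccc2OCc2ccccc2)cc1)C(=O)OC | intermediate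
5 | sodium 4-toluenesulfinate | Cc1ccc(S(=O)[O-])cc1.[Na+] | starting material
6 | methyl (2S)-3-{4-[2-(benzyloxy)-5-(bromomethyl)phenoxy]phenyl}-2-(Boc-amino)propanoate | CC(C)(C)OC(=O)N[C@@H](Cc1ccc(Oc2cc(CBr)ccc2OCc2ccccc2)cc1)C(=O)OC | intermediate (not isolated)
7 | methyl (2S)-3-{4-[2-(benzyloxy)-5-(tosylmethyl)phenoxy]phenyl}-2-(Boc-amino)propanoate | CC(C)(C)OC(=O)N[C@@H](Cc1ccc(Oc2cc(CS(=O)(=O)c3ccc(C)cc3)ccc2OCc2ccccc2)cc1)C(=O)OC | intermediate
8 | tert-butyl N-[(2S)-1-{4-[2-(benzyloxy)-5-(tosylmethyl)phenoxy]phenyl}-3-oxopropan-2-yl]carbamate | CC(C)(C)OC(=O)N[C@@H](Cc1ccc(Oc2cc(CS(=O)(=O)c3ccc(C)cc3)ccc2OCc2ccccc2)cc1)C=O | intermediate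
9 | dimethyl aminomalonate hydrochloride | COC(=O)C(N)C(=O)OC.Cl | starting material
10 | dimethyl 2-{[(2S)-2-(Boc-amino)-3-{4-[2-(benzyloxy)-5-(tosylmethyl)phenoxy]phenyl}propyl]amino}malonate | CC(C)(C)OC(=O)N[C@@H](Cc1ccc(Oc2cc(CS(=O)(=O)c3ccc(C)cc3)ccc2OCc2ccccc2)cc1)CNC(C(=O)OC)C(=O)OC | intermediate
11 | dimethyl 2-{[(2S)-2-amino-3-{4-[2-(benzyloxy)-5-(tosylmethyl)phenoxy]phenyl}propyl]amino}malonate bis(trifluoroacetate) | N[C@@H](Cc1ccc(Oc2cc(CS(=O)(=O)c3ccc(C)cc3)ccc2OCc2ccccc2)cc1)CNC(C(=O)OC)C(=O)OC.OC(=O)C(F)(F)F.OC(=O)C(F)(F)F | intermediate (not isolated)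
12 | methyl (2RS,5S)-5-{4-[2-(benzyloxy)-5-(tosylmethyl)phenoxy]benzyl}-3-oxopiperazine-2-carboxylate | COC(=O)C1NC[C@H](Cc2ccc(Oc3cc(CS(=O)(=O)c4ccc(C)cc4)ccc3OCc3ccccc3)cc2)NC1=O | intermediate
13 | 1-tert-butyl 2-methyl (2RS,5S)-5-{4-[2-(benzyloxy)-5-(tosylmethyl)phenoxy]benzyl}-3-oxopiperazine-1,2-dicarboxylate | COC(=O)C1N(C(=O)OC(C)(C)C)C[C@H](Cc2ccc(Oc3cc(CS(=O)(=O)c4ccc(C)cc4)ccc3OCc3ccccc3)cc2)NC1=O | intermediate
14 | 1-tert-butyl 2-methyl (2RS,5S)-5-{4-[2-hydroxy-5-(tosylmethyl)phenoxy]benzyl}-3-oxopiperazine-1,2-dicarboxylate | COC(=O)C1N(C(=O)OC(C)(C)C)C[C@H](Cc2ccc(Oc3cc(CS(=O)(=O)c4ccc(C)cc4)ccc3O)cc2)NC1=O | intermediate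
15 | para-quinone methide: 1-tert-butyl 2-methyl (5S)-5-{4-[(3-methylidene-6-oxocyclohexa-1,4-dien-1-yl)oxy]benzyl}-3-oxopiperazine-1,2-dicarboxylate | COC(=O)C1N(C(=O)OC(C)(C)C)C[C@H](Cc2ccc(OC3=CC(=C)C=CC3=O)cc2)NC1=O | intermediate (not isolated)
16 | macrocyclic piperazinone ester: (2S,5S)-1-Boc-2-(methoxycarbonyl)-3-oxopiperazine bridged from C2 (CH2 to ring A, para to its free OH) to C5 (CH2 to ring B) through the diaryl ether | Oc1ccc4cc1Oc2ccc(cc2)C[C@H]3CN(C(=O)OC(C)(C)C)[C@](C(=O)OC)(C(=O)N3)C4 | intermediate
17 | carboxylic acid corresponding to 16 | Oc1ccc4cc1Oc2ccc(cc2)C[C@H]3CN(C(=O)OC(C)(C)C)[C@](C(=O)O)(C(=O)N3)C4 | intermediate (not isolated)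
18 | macrocyclic (2S,5S)-1-Boc-3-oxopiperazine with free ring A phenol (cis lactam) | Oc1ccc4cc1Oc2ccc(cc2)C[C@H]3CN(C(=O)OC(C)(C)C)[C@H](C(=O)N3)C4 | intermediate
19 | macrocyclic (2S,5S)-N1-Boc piperazine phenol | Oc1ccc4cc1Oc2ccc(cc2)C[C@H]3CN(C(=O)OC(C)(C)C)[C@H](CN3)C4 | intermediate (not isolated)
20 | macrocyclic (2S,5S)-N1,N4-bis-Boc piperazine phenol | Oc1ccc4cc1Oc2ccc(cc2)C[C@H]3CN(C(=O)OC(C)(C)C)[C@H](CN3C(=O)OC(C)(C)C)C4 | intermediate
21 | bis-Boc macrocyclic salicylaldehyde (CHO ortho to the ring A OH) | Oc1c(C=O)cc4cc1Oc2ccc(cc2)C[C@H]3CN(C(=O)OC(C)(C)C)[C@H](CN3C(=O)OC(C)(C)C)C4 | intermediate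
22 | 2,5,6-triaminopyrimidin-4(3H)-one sulfate | Nc1nc(N)c(N)c(=O)[nH]1.OS(=O)(=O)O | starting material
23 | Schiff base of 21 with the 5-amino group of the triaminopyrimidinone | Nc1nc(N)c(/N=C/c2cc4cc(c2O)Oc5ccc(cc5)C[C@H]3CN(C(=O)OC(C)(C)C)[C@H](CN3C(=O)OC(C)(C)C)C4)c(=O)[nH]1 | intermediate (not isolated)
24 | 8-aryl-7,8-dihydroguanine (aminal, C8 epimers) | Nc1nc2NC(c3cc4cc(c3O)Oc5ccc(cc5)C[C@H]6CN(C(=O)OC(C)(C)C)[C@H](CN6C(=O)OC(C)(C)C)C4)Nc2c(=O)[nH]1 | intermediate (not isolated)
25 | N1,N4-bis-Boc guanipiperazine A | Nc1nc2nc(-c3cc4cc(c3O)Oc5ccc(cc5)C[C@H]6CN(C(=O)OC(C)(C)C)[C@H](CN6C(=O)OC(C)(C)C)C4)[nH]c2c(=O)[nH]1 | intermediate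
26 | guanipiperazine A | Nc1nc2nc(-c3cc4cc(c3O)Oc3ccc(cc3)C[C@H]3CN[C@H](CN3)C4)[nH]c2c(=O)[nH]1 | target

## Step count and risk

Total step count: 14. Longest linear sequence: 14 steps (1 to 26).

**Step 9 (key step, proposed new method).** The most likely failure is oligomerisation by intermolecular 1,6-addition, or capture of the quinone methide by water. The conformer that folds ring A over the enolate (C5 arm axial) may be a minor one, and an unsubstituted para-quinone methide does not wait for it.

The fallback replaces the transient electrophile by a persistent one and uses a classical cyclophane-forming carbanion alkylation. It sets out from 4 and returns at 16.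
- Alcohol 4 is silylated (t-BuPh2SiCl, imidazole) to tert-butyldiphenylsilyl ether F1.
- i-Bu2AlH at −78 °C gives amino aldehyde F2, and reductive amination with 9 (NaBH(OAc)3) gives amino malonate F3.
- Boc removal under non-ionising conditions (Me3SiOTf, 2,6-lutidine; MeOH) and lactamisation (Et3N, MeOH) give piperazinone F4, and Boc2O gives carbamate F5.
- Bu4NF buffered with AcOH frees benzylic alcohol F6, and CBr4/PPh3 gives benzylic bromide F7.
- Slow addition of F7 to Cs2CO3 in MeCN closes the ring by SN2 alkylation of the same C2 carbanion, with the ring A oxygen still benzylated, giving macrocyclic benzyl ether F8.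
- Hydrogenolysis (H2, Pd/C) gives 16.

**Step 1.** Partial epimerisation of the α-centre of the amino ester by carbonate at 90 °C, or a sluggish coupling of the ortho-alkoxy phenol, is the main concern.

The fallback is an oxidative copper coupling at room temperature. It sets out from 1 and returns at 3.
- Miyaura borylation (B2pin2, Pd(dppf)Cl2, KOAc) gives pinacol boronate F9.
- NaIO4/NH4OAc gives boronic acid F10.
- Chan–Lam–Evans coupling with 2 (Cu(OAc)2, pyridine, 4 Å MS, CH2Cl2, air) gives 3.

**Step 4.** Over-reduction to the alcohol and α-epimerisation of the aldehyde during work-up are likely, because the tetrahedral aluminate is only marginally stable.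

The fallback sets out from 7 and returns at 8. Full reduction with LiBH4 gives amino alcohol F11, and Parikh–Doering oxidation (SO3·pyridine, DMSO, i-Pr2NEt, 0 °C) gives 8, used at once.

**Step 10.** The quaternary ester may saponify slowly, and prolonged hydroxide could open the lactam or fragment the phenoxide by retro-1,6-addition.

The fallback sets out from 16 and returns at 18 with no new compound. It is a neutral Krapcho dealkoxycarbonylation (LiCl, wet DMSO, 130 °C), in which chloride attacks the ester methyl group. Any thermal loss of the N1 carbamate is repaired by the Boc2O treatment of step 11.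

**Step 13.** The hydrogen-bonded salicylidene imine may cyclise and dehydrogenate incompletely, or the electron-rich phenol may be oxidised instead.

The fallback is a non-oxidative Traube sequence. It sets out from 21 and returns at 25.
- Pinnick oxidation (NaClO2, NaH2PO4, 2-methyl-2-butene) gives salicylic acid F12.
- Amide coupling with the 5-amino group of 22 (EDC·HCl, HOBt, i-Pr2NEt, DMF) gives 5-aroylamino pyrimidinone F13.
- Cyclodehydration (aq. NaOH, EtOH, 80 °C) gives 25.

## Further compounds

F1 | step 9 | methyl (2S)-3-{4-[2-(benzyloxy)-5-{[(tert-butyldiphenylsilyl)oxy]methyl}phenoxy]phenyl}-2-(Boc-amino)propanoate | CC(C)(C)OC(=O)N[C@@H](Cc1ccc(Oc2cc(CO[Si](c3ccccc3)(c3ccccc3)C(C)(C)C)ccc2OCc2ccccc2)cc1)C(=O)OC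
F2 | step 9 | tert-butyl N-[(2S)-1-{4-[2-(benzyloxy)-5-{[(tert-butyldiphenylsilyl)oxy]methyl}phenoxy]phenyl}-3-oxopropan-2-yl]carbamate | CC(C)(C)OC(=O)N[C@@H](Cc1ccc(Oc2cc(CO[Si](c3ccccc3)(c3ccccc3)C(C)(C)C)ccc2OCc2ccccc2)cc1)C=O
F3 | step 9 | dimethyl 2-{[(2S)-2-(Boc-amino)-3-{4-[2-(benzyloxy)-5-{[(tert-butyldiphenylsilyl)oxy]methyl}phenoxy]phenyl}propyl]amino}malonate | CC(C)(C)OC(=O)N[C@@H](Cc1ccc(Oc2cc(CO[Si](c3ccccc3)(c3ccccc3)C(C)(C)C)ccc2OCc2ccccc2)cc1)CNC(C(=O)OC)C(=O)OC
F4 | step 9 | methyl (2RS,5S)-5-{4-[2-(benzyloxy)-5-{[(tert-butyldiphenylsilyl)oxy]methyl}phenoxy]benzyl}-3-oxopiperazine-2-carboxylate | COC(=O)C1NC[C@H](Cc2ccc(Oc3cc(CO[Si](c4ccccc4)(c4ccccc4)C(C)(C)C)ccc3OCc3ccccc3)cc2)NC1=O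
F5 | step 9 | 1-tert-butyl 2-methyl (2RS,5S)-5-{4-[2-(benzyloxy)-5-{[(tert-butyldiphenylsilyl)oxy]methyl}phenoxy]benzyl}-3-oxopiperazine-1,2-dicarboxylate | COC(=O)C1N(C(=O)OC(C)(C)C)C[C@H](Cc2ccc(Oc3cc(CO[Si](c4ccccc4)(c4ccccc4)C(C)(C)C)ccc3OCc3ccccc3)cc2)NC1=O
F6 | step 9 | 1-tert-butyl 2-methyl (2RS,5S)-5-{4-[2-(benzyloxy)-5-(hydroxymethyl)phenoxy]benzyl}-3-oxopiperazine-1,2-dicarboxylate | COC(=O)C1N(C(=O)OC(C)(C)C)C[C@H](Cc2ccc(Oc3cc(CO)ccc3OCc3ccccc3)cc2)NC1=O
F7 | step 9 | 1-tert-butyl 2-methyl (2RS,5S)-5-{4-[2-(benzyloxy)-5-(bromomethyl)phenoxy]benzyl}-3-oxopiperazine-1,2-dicarboxylate | COC(=O)C1N(C(=O)OC(C)(C)C)C[C@H](Cc2ccc(Oc3cc(CBr)ccc3OCc3ccccc3)cc2)NC1=O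
F8 | step 9 | O-benzyl ether of macrocyclic piperazinone ester 16 | C(c1ccccc1)Oc1ccc4cc1Oc2ccc(cc2)C[C@H]3CN(C(=O)OC(C)(C)C)[C@](C(=O)OC)(C(=O)N3)C4
F9 | step 1 | methyl (2S)-2-(Boc-amino)-3-[4-(4,4,5,5-tetramethyl-1,3,2-dioxaborolan-2-yl)phenyl]propanoate | CC(C)(C)OC(=O)N[C@@H](Cc1ccc(B2OC(C)(C)C(C)(C)O2)cc1)C(=O)OC
F10 | step 1 | methyl (2S)-2-(Boc-amino)-3-(4-boronophenyl)propanoate | CC(C)(C)OC(=O)N[C@@H](Cc1ccc(B(O)O)cc1)C(=O)OC
F11 | step 4 | tert-butyl N-[(2S)-1-{4-[2-(benzyloxy)-5-(tosylmethyl)phenoxy]phenyl}-3-hydroxypropan-2-yl]carbamate | CC(C)(C)OC(=O)N[C@@H](Cc1ccc(Oc2cc(CS(=O)(=O)c3ccc(C)cc3)ccc2OCc2ccccc2)cc1)CO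
F0 | step 10 | none | none
F12 | step 13 | bis-Boc macrocyclic salicylic acid (CO2H in place of the CHO of 21) | OC(=O)c1cc4cc(c1O)Oc2ccc(cc2)C[C@H]3CN(C(=O)OC(C)(C)C)[C@H](CN3C(=O)OC(C)(C)C)C4
F13 | step 13 | N-(2,6-diamino-4-oxo-3,4-dihydropyrimidin-5-yl) amide of F12 | Nc1nc(N)c(NC(=O)c2cc4cc(c2O)Oc5ccc(cc5)C[C@H]3CN(C(=O)OC(C)(C)C)[C@H](CN3C(=O)OC(C)(C)C)C4)c(=O)[nH]1
A1 | alternative 1 | N-phthaloyl-3-(4-iodophenoxy)-4-methoxy-L-phenylalanyl-L-alanine 8-quinolinylamide | O=C1c2ccccc2C(=O)N1[C@@H](Cc3ccc(OC)c(c3)Oc4ccc(I)cc4)C(=O)N[C@@H](C)C(=O)Nc5cccc6cccnc56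
A2 | alternative 1 | 14-membered cyclophane lactam with quinolinyl amide | O=C1c2ccccc2C(=O)N1[C@H]3Cc4ccc(OC)c(c4)Oc5ccc(cc5)C[C@H](NC3=O)C(=O)Nc6cccc7cccnc67
A3 | alternative 2 | bis-Boc macrocyclic salicylaldehyde (same structure as 21) | Oc1c(C=O)cc4cc1Oc2ccc(cc2)C[C@H]3CN(C(=O)OC(C)(C)C)[C@H](CN3C(=O)OC(C)(C)C)C4
A4 | alternative 2 | N,N'-bis-Boc guanipiperazine A (same structure as 25) | Nc1nc2nc(-c3cc4cc(c3O)Oc5ccc(cc5)C[C@H]6CN(C(=O)OC(C)(C)C)[C@H](CN6C(=O)OC(C)(C)C)C4)[nH]c2c(=O)[nH]1
A5 | alternative 3 | azido aldehyde with N-Boc-N-(tributylstannylmethyl)amine | COc1ccc(CC=O)cc1Oc2ccc(cc2)C[C@@H](CN=[N+]=[N-])N(C[Sn](CCCC)(CCCC)CCCC)C(=O)OC(C)(C)C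
A6 | alternative 3 | 14-membered macrocyclic imine | COc1ccc2cc1Oc1ccc(cc1)C[C@H](N(C[Sn](CCCC)(CCCC)CCCC)C(=O)OC(C)(C)C)CN=CC2
A7 | alternative 3 | mono-Boc O-methyl macrocyclic piperazine | COc1ccc4cc1Oc2ccc(cc2)C[C@H]3CN[C@H](CN3C(=O)OC(C)(C)C)C4
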